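**Retrosynthetic overview**

- Ring C is opened last: the flavonol goes back (C2–O1 and C3–C(aroyl) bonds) to a Baker–Venkataraman diketone, made from an ω-(methoxymethoxy) 2-hydroxyaryl ketone and 3,4-bis(silyloxy)benzoyl chloride (ring B, from 3,4-dihydroxybenzoic acid).
- The ω-alkoxy ketone comes from a ring A phenol by ortho-formylation at C4a, addition of MOMOCH2Li and oxidation.
- Ring A is made by a Danheiser benzannulation of a 2-silyloxyvinyl diazo ketone (from biacetyl) with a prenyl-substituted siloxyalkyne (from 4-methylpent-3-enoic acid). The strategy rests on the fact that C8, the prenyl-bearing carbon, sits between the oxygen-bearing carbons C7 and C8a of ring A, whose oxygens at C5, C7 and C8a are meta to one another; the annulation delivers them as OTBS, OTIPS and free OH.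
- Order of ring formation: ring B is bought, ring A is closed in step 5, ring C in step 13.

Key step: step 5

Remark on the chemistry: the target has no stereocenter; compounds 11, 16 and 22 are racemic and their stereocenters disappear later. Tributyl[(methoxymethoxy)methyl]stannane, 2,2,2-trifluoroethyl trifluoroacetate and methanesulfonyl azide are taken as purchased or freshly made reagents.

**Route**

Step 1
Reactants: 1 biacetyl
Product: 2 3-[(tert-butyldimethylsilyl)oxy]but-3-en-2-one
Conditions: TBSOTf (0.95 equiv), Et3N, CH2Cl2, −78 → 0 °C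
Reagents that add atoms: tert-butyldimethylsilyl trifluoromethanesulfonate, CC(C)(C)[Si](C)(C)OS(=O)(=O)C(F)(F)F
Why: Soft enolization of the 1,2-diketone with silyl triflate and amine (silyl enol ether formation) should stop at the monosilyl enol ether when the diketone is in slight excess, because the second enolization to the bis(silyloxy)diene is slower.

Step 2
Reactants: 2 3-[(tert-butyldimethylsilyl)oxy]but-3-en-2-one
Product: 4 3-[(tert-butyldimethylsilyl)oxy]-1-diazobut-3-en-2-one, via trifluoroacetyl diketone 3 (not isolated)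
Conditions: LiN(SiMe3)2, THF, −78 °C; CF3CO2CH2CF3; cold dilute HCl wash; then MsN3, Et3N, H2O (1 equiv), MeCN, rt
Reagents that add atoms: methanesulfonyl azide, CS(=O)(=O)N=[N+]=[N-] (the two diazo nitrogens); 2,2,2-trifluoroethyl trifluoroacetate, O=C(OCC(F)(F)F)C(F)(F)F (its acyl group reaches intermediate 3 only and is lost again)
Why: Detrifluoroacetylative diazo transfer: the kinetic lithium enolate of the methyl ketone is C-trifluoroacetylated to the activated diketone 3, which undergoes Regitz-type diazo transfer with loss of the trifluoroacetyl group as the N-sulfonyl amide, a sequence designed for base-sensitive enones.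

Step 3
Reactants: 5 4-methylpent-3-enoic acid
Product: 6 ethyl 4-methylpent-3-enoate
Conditions: EtI, K2CO3, DMF, rt
Reagents that add atoms: iodoethane, CCI
Why: Carboxylate O-alkylation under mildly basic conditions avoids the acid-catalysed lactonization to the γ-lactone that a Fischer esterification of this β,γ-unsaturated acid would invite.

Step 4
Reactants: 6 ethyl 4-methylpent-3-enoate
Product: 9 triisopropyl[(5-methylhex-4-en-1-yn-1-yl)oxy]silane, via lithium dibromoenolate 7 (not isolated), via lithium ynolate 8 (not isolated)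
Conditions: CH2Br2, LiTMP (lithium 2,2,6,6-tetramethylpiperidide), THF, −78 °C; then LiN(SiMe3)2; then n-BuLi, −78 → 0 °C; then TIPSCl, −78 °C → rt
Reagents that add atoms: dibromomethane, BrCBr; triisopropylsilyl chloride, CC(C)[Si](Cl)(C(C)C)C(C)C
Why: Kowalski ester homologation stopped at the ynolate: LiCHBr2 adds to the ester, enolate 7 undergoes bromine–lithium exchange and a carbenoid 1,2-shift of the prenyl group to ynolate 8, and the bulky silyl chloride traps it on oxygen as the silyl ynol ether.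

Step 5
Reactants: 4 3-[(tert-butyldimethylsilyl)oxy]-1-diazobut-3-en-2-one; 9 triisopropyl[(5-methylhex-4-en-1-yn-1-yl)oxy]silane (1.3 equiv)
Product: 14 5-[(tert-butyldimethylsilyl)oxy]-2-(3-methylbut-2-en-1-yl)-3-[(triisopropylsilyl)oxy]phenol, via vinylketene 10 (not isolated), via vinylcyclobutenone 11 (not isolated), via dienylketene 12 (not isolated), via cyclohexadienone 13 (not isolated)
Conditions: hν (254 nm, low-pressure Hg lamps, quartz), degassed ClCH2CH2Cl, rt; then 80 °C
Reagents that add atoms: none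
Why: Irradiation expels N2 from 4 and the silyloxyvinyl group migrates (Wolff rearrangement) to give vinylketene 10, whose ketene carbon is attacked by the nucleophilic, prenyl-bearing carbon of the siloxyalkyne in a regiospecific (2+2) cycloaddition that forms the C8–C8a and C6–C7 bonds of cyclobutenone 11. Reversible four-electron electrocyclic opening of 11 (light or heat) gives dienylketene 12, and six-electron electrocyclization of 12 forms C4a–C8a and closes ring A as cyclohexadienone 13, which enolizes to the phenol. This is the photochemical Wolff variant of the Danheiser benzannulation, established for α-diazo enones with triisopropylsiloxyalkynes as a route to resorcinol monosilyl ethers. No stereocenter remains, since the one in 11 is lost on ring opening. The step needs regioselectivity only, and the polarization of the ynol ether secures it: the prenyl carbon lands between the new free hydroxyl (C8a) and the OTIPS carbon (C7), while C5 carries OTBS. The trisubstituted prenyl alkene is far less ketenophilic than the siloxyalkyne and should be left alone.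

Step 6
Reactants: 14 5-[(tert-butyldimethylsilyl)oxy]-2-(3-methylbut-2-en-1-yl)-3-[(triisopropylsilyl)oxy]phenol
Product: 15 6-[(tert-butyldimethylsilyl)oxy]-2-hydroxy-3-(3-methylbut-2-en-1-yl)-4-[(triisopropylsilyl)oxy]benzaldehyde
Conditions: MgCl2 (anhydrous), Et3N, (CH2O)n, THF, 65 °C
Reagents that add atoms: paraformaldehyde (formaldehyde unit), C=O
Why: Magnesium-mediated ortho-formylation: the magnesium phenoxide delivers formaldehyde within a chelate to the only unsubstituted ortho carbon (the later C4a), a second formaldehyde oxidizes the hydroxymethyl intermediate, and the para carbon C6 is not attacked.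

Step 7
Reactants: 15 6-[(tert-butyldimethylsilyl)oxy]-2-hydroxy-3-(3-methylbut-2-en-1-yl)-4-[(triisopropylsilyl)oxy]benzaldehyde
Product: 16 3-[(tert-butyldimethylsilyl)oxy]-2-[1-hydroxy-2-(methoxymethoxy)ethyl]-6-(3-methylbut-2-en-1-yl)-5-[(triisopropylsilyl)oxy]phenol (racemic)
Conditions: Bu3SnCH2OMOM (2.4 equiv), n-BuLi (2.3 equiv), THF, −78 °C; then 15, −78 °C; NH4Cl (aq) at −78 °C; crude product used at once
Reagents that add atoms: tributyl[(methoxymethoxy)methyl]stannane, CCCC[Sn](CCCC)(CCCC)COCOC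
Why: Tin–lithium exchange gives the α-alkoxy organolithium MOMOCH2Li (a hydroxymethyl anion equivalent), whose first equivalent deprotonates the phenol and whose second adds 1,2 to the aldehyde; the cold quench should keep the new lithium alkoxide from taking over the neighbouring aryl TBS group, and the racemic carbinol center is removed in step 8.

Step 8
Reactants: 16 3-[(tert-butyldimethylsilyl)oxy]-2-[1-hydroxy-2-(methoxymethoxy)ethyl]-6-(3-methylbut-2-en-1-yl)-5-[(triisopropylsilyl)oxy]phenol
Product: 17 1-{6-[(tert-butyldimethylsilyl)oxy]-2-hydroxy-3-(3-methylbut-2-en-1-yl)-4-[(triisopropylsilyl)oxy]phenyl}-2-(methoxymethoxy)ethan-1-one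
Conditions: MnO2 (activated, excess), CH2Cl2, rt
Reagents that add atoms: none
Why: MnO2 oxidizes the electron-rich benzylic alcohol selectively (benzylic alcohol oxidation) and should leave the prenyl alkene, the acetal and the silyl ethers untouched, the product being stabilized by the phenol-to-ketone hydrogen bond.

Step 9
Reactants: 18 3,4-dihydroxybenzoic acid
Product: 19 tert-butyldimethylsilyl 3,4-bis[(tert-butyldimethylsilyl)oxy]benzoate
Conditions: TBSCl (3.5 equiv), imidazole, DMF, rt
Reagents that add atoms: tert-butyldimethylsilyl chloride, CC(C)(C)[Si](C)(C)Cl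
Why: Exhaustive silylation with silyl chloride and imidazole covers both phenols and the carboxylic acid in one operation.

Step 10
Reactants: 19 tert-butyldimethylsilyl 3,4-bis[(tert-butyldimethylsilyl)oxy]benzoate
Product: 20 3,4-bis[(tert-butyldimethylsilyl)oxy]benzoyl chloride
Conditions: (COCl)2, DMF (cat.), CH2Cl2, 0 °C → rt
Reagents that add atoms: oxalyl chloride, O=C(Cl)C(=O)Cl
Why: Silyl esters are converted by oxalyl chloride and catalytic DMF (chloroiminium activation) directly into acid chlorides with loss of the silyl chloride, so no HCl is formed and the aryl silyl ethers should survive.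

Step 11
Reactants: 17 1-{6-[(tert-butyldimethylsilyl)oxy]-2-hydroxy-3-(3-methylbut-2-en-1-yl)-4-[(triisopropylsilyl)oxy]phenyl}-2-(methoxymethoxy)ethan-1-one; 20 3,4-bis[(tert-butyldimethylsilyl)oxy]benzoyl chloride
Product: 21 3-[(tert-butyldimethylsilyl)oxy]-2-[(methoxymethoxy)acetyl]-6-(3-methylbut-2-en-1-yl)-5-[(triisopropylsilyl)oxy]phenyl 3,4-bis[(tert-butyldimethylsilyl)oxy]benzoate
Conditions: Et3N, DMAP (cat.), CH2Cl2, 0 °C → rt
Reagents that add atoms: none
Why: DMAP-catalysed O-acylation (nucleophilic catalysis through the acylpyridinium ion) of the hydrogen-bonded, ortho-substituted phenol sets up the Baker–Venkataraman substrate.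

Step 12
Reactants: 21 3-[(tert-butyldimethylsilyl)oxy]-2-[(methoxymethoxy)acetyl]-6-(3-methylbut-2-en-1-yl)-5-[(triisopropylsilyl)oxy]phenyl 3,4-bis[(tert-butyldimethylsilyl)oxy]benzoate
Product: 22 1-{3,4-bis[(tert-butyldimethylsilyl)oxy]phenyl}-3-{6-[(tert-butyldimethylsilyl)oxy]-2-hydroxy-3-(3-methylbut-2-en-1-yl)-4-[(triisopropylsilyl)oxy]phenyl}-2-(methoxymethoxy)propane-1,3-dione (racemic, keto form drawn)
Conditions: LiN(SiMe3)2 (3 equiv), THF, −78 → 0 °C; then NH4Cl (aq)
Reagents that add atoms: none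
Why: Baker–Venkataraman rearrangement: the α-alkoxy ketone enolate attacks the neighbouring aryl ester through a six-membered transition state and the O-to-C acyl shift gives the 1,3-diketone, while the non-nucleophilic amide base at low temperature should spare the aryl silyl ethers; the labile C2 center vanishes in step 13.

Step 13
Reactants: 22 1-{3,4-bis[(tert-butyldimethylsilyl)oxy]phenyl}-3-{6-[(tert-butyldimethylsilyl)oxy]-2-hydroxy-3-(3-methylbut-2-en-1-yl)-4-[(triisopropylsilyl)oxy]phenyl}-2-(methoxymethoxy)propane-1,3-dione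
Product: 24 2-{3,4-bis[(tert-butyldimethylsilyl)oxy]phenyl}-5-[(tert-butyldimethylsilyl)oxy]-3-hydroxy-8-(3-methylbut-2-en-1-yl)-7-[(triisopropylsilyl)oxy]-4H-chromen-4-one, via 3-(methoxymethoxy)flavone 23 (not isolated)
Conditions: p-TsOH·H2O (0.3 equiv), MeOH/THF, 45 °C
Reagents that add atoms: none
Why: Acid-catalysed cyclodehydration of the 2-hydroxyaryl 1,3-diketone closes ring C by 6-exo-trig attack of the phenol oxygen on the aroyl carbonyl and loss of water, and the same acid transacetalizes the enol MOM ether of 23 to methanol; the aryl silyl ethers are slow to cleave in acid, so the 7-OTIPS group should keep the prenyl group from closing a chroman onto a free ortho hydroxyl, and any early loss of the 5-O-silyl group would converge in step 14.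

Step 14
Reactants: 24 2-{3,4-bis[(tert-butyldimethylsilyl)oxy]phenyl}-5-[(tert-butyldimethylsilyl)oxy]-3-hydroxy-8-(3-methylbut-2-en-1-yl)-7-[(triisopropylsilyl)oxy]-4H-chromen-4-one
Product: 25 8-prenylquercetin, 2-(3,4-dihydroxyphenyl)-3,5,7-trihydroxy-8-(3-methylbut-2-en-1-yl)-4H-chromen-4-one
Conditions: Bu4NF, AcOH (1:1, 6 equiv), THF, 0 °C → rt, under Ar
Reagents that add atoms: none
Why: Fluoride-induced desilylation of the four aryl silyl ethers, buffered with acetic acid so that no catechol or flavonol anion is exposed to air, should release the target without touching the acid-sensitive prenyl group.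

**Compound list**

1 | biacetyl (butane-2,3-dione) | CC(=O)C(C)=O | starting material
2 | 3-[(tert-butyldimethylsilyl)oxy]but-3-en-2-one | C=C(O[Si](C)(C)C(C)(C)C)C(C)=O | intermediate
3 | 5-[(tert-butyldimethylsilyl)oxy]-1,1,1-trifluorohex-5-ene-2,4-dione | C=C(O[Si](C)(C)C(C)(C)C)C(=O)CC(=O)C(F)(F)F | intermediate
4 | 3-[(tert-butyldimethylsilyl)oxy]-1-diazobut-3-en-2-one | C=C(O[Si](C)(C)C(C)(C)C)C(=O)C=[N+]=[N-] | intermediate
5 | 4-methylpent-3-enoic acid | CC(C)=CCC(=O)O | starting material
6 | ethyl 4-methylpent-3-enoate | CCOC(=O)CC=C(C)C | intermediate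
7 | lithium 1,1-dibromo-5-methylhexa-1,4-dien-2-olate | [Li+].[O-]C(CC=C(C)C)=C(Br)Br | intermediate
8 | lithium 5-methylhex-4-en-1-yn-1-olate | [Li+].[O-]C#CCC=C(C)C | intermediate
9 | triisopropyl[(5-methylhex-4-en-1-yn-1-yl)oxy]silane | CC(C)=CCC#CO[Si](C(C)C)(C(C)C)C(C)C | intermediate
10 | 3-[(tert-butyldimethylsilyl)oxy]buta-1,3-dien-1-one | C=C(O[Si](C)(C)C(C)(C)C)C=C=O | intermediate
11 | 4-{1-[(tert-butyldimethylsilyl)oxy]ethenyl}-2-(3-methylbut-2-en-1-yl)-3-[(triisopropylsilyl)oxy]cyclobut-2-en-1-one (racemic) | CC(C)=CCC1=C(O[Si](C(C)C)(C(C)C)C(C)C)C(C(=C)O[Si](C)(C)C(C)(C)C)C1=O | intermediate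
12 | (3E)-5-[(tert-butyldimethylsilyl)oxy]-2-(3-methylbut-2-en-1-yl)-3-[(triisopropylsilyl)oxy]hexa-1,3,5-trien-1-one (C2 and C5 cis across C3=C4) | O=C=C(CC=C(C)C)/C(O[Si](C(C)C)(C(C)C)C(C)C)=C\C(=C)O[Si](C)(C)C(C)(C)C | intermediate
13 | 5-[(tert-butyldimethylsilyl)oxy]-2-(3-methylbut-2-en-1-yl)-3-[(triisopropylsilyl)oxy]cyclohexa-2,4-dien-1-one | O=C1CC(O[Si](C)(C)C(C)(C)C)=CC(O[Si](C(C)C)(C(C)C)C(C)C)=C1CC=C(C)C | intermediate
14 | 5-[(tert-butyldimethylsilyl)oxy]-2-(3-methylbut-2-en-1-yl)-3-[(triisopropylsilyl)oxy]phenol | CC(C)=CCc1c(O)cc(O[Si](C)(C)C(C)(C)C)cc1O[Si](C(C)C)(C(C)C)C(C)C | intermediate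
15 | 6-[(tert-butyldimethylsilyl)oxy]-2-hydroxy-3-(3-methylbut-2-en-1-yl)-4-[(triisopropylsilyl)oxy]benzaldehyde | O=Cc1c(O)c(CC=C(C)C)c(O[Si](C(C)C)(C(C)C)C(C)C)cc1O[Si](C)(C)C(C)(C)C | intermediate
16 | 3-[(tert-butyldimethylsilyl)oxy]-2-[1-hydroxy-2-(methoxymethoxy)ethyl]-6-(3-methylbut-2-en-1-yl)-5-[(triisopropylsilyl)oxy]phenol (racemic) | COCOCC(O)c1c(O)c(CC=C(C)C)c(O[Si](C(C)C)(C(C)C)C(C)C)cc1O[Si](C)(C)C(C)(C)C | intermediate
17 | 1-{6-[(tert-butyldimethylsilyl)oxy]-2-hydroxy-3-(3-methylbut-2-en-1-yl)-4-[(triisopropylsilyl)oxy]phenyl}-2-(methoxymethoxy)ethan-1-one | COCOCC(=O)c1c(O)c(CC=C(C)C)c(O[Si](C(C)C)(C(C)C)C(C)C)cc1O[Si](C)(C)C(C)(C)C | intermediate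
18 | 3,4-dihydroxybenzoic acid | O=C(O)c1ccc(O)c(O)c1 | starting material
19 | tert-butyldimethylsilyl 3,4-bis[(tert-butyldimethylsilyl)oxy]benzoate | CC(C)(C)[Si](C)(C)OC(=O)c1ccc(O[Si](C)(C)C(C)(C)C)c(O[Si](C)(C)C(C)(C)C)c1 | intermediate
20 | 3,4-bis[(tert-butyldimethylsilyl)oxy]benzoyl chloride | O=C(Cl)c1ccc(O[Si](C)(C)C(C)(C)C)c(O[Si](C)(C)C(C)(C)C)c1 | intermediate
21 | 3-[(tert-butyldimethylsilyl)oxy]-2-[(methoxymethoxy)acetyl]-6-(3-methylbut-2-en-1-yl)-5-[(triisopropylsilyl)oxy]phenyl 3,4-bis[(tert-butyldimethylsilyl)oxy]benzoate | COCOCC(=O)c1c(OC(=O)c2ccc(O[Si](C)(C)C(C)(C)C)c(O[Si](C)(C)C(C)(C)C)c2)c(CC=C(C)C)c(O[Si](C(C)C)(C(C)C)C(C)C)cc1O[Si](C)(C)C(C)(C)C | intermediate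
22 | 1-{3,4-bis[(tert-butyldimethylsilyl)oxy]phenyl}-3-{6-[(tert-butyldimethylsilyl)oxy]-2-hydroxy-3-(3-methylbut-2-en-1-yl)-4-[(triisopropylsilyl)oxy]phenyl}-2-(methoxymethoxy)propane-1,3-dione (racemic) | COCOC(C(=O)c1ccc(O[Si](C)(C)C(C)(C)C)c(O[Si](C)(C)C(C)(C)C)c1)C(=O)c1c(O)c(CC=C(C)C)c(O[Si](C(C)C)(C(C)C)C(C)C)cc1O[Si](C)(C)C(C)(C)C | intermediate
23 | 2-{3,4-bis[(tert-butyldimethylsilyl)oxy]phenyl}-5-[(tert-butyldimethylsilyl)oxy]-3-(methoxymethoxy)-8-(3-methylbut-2-en-1-yl)-7-[(triisopropylsilyl)oxy]-4H-chromen-4-one | COCOc1c(-c2ccc(O[Si](C)(C)C(C)(C)C)c(O[Si](C)(C)C(C)(C)C)c2)oc2c(CC=C(C)C)c(O[Si](C(C)C)(C(C)C)C(C)C)cc(O[Si](C)(C)C(C)(C)C)c2c1=O | intermediate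
24 | 2-{3,4-bis[(tert-butyldimethylsilyl)oxy]phenyl}-5-[(tert-butyldimethylsilyl)oxy]-3-hydroxy-8-(3-methylbut-2-en-1-yl)-7-[(triisopropylsilyl)oxy]-4H-chromen-4-one | CC(C)=CCc1c(O[Si](C(C)C)(C(C)C)C(C)C)cc(O[Si](C)(C)C(C)(C)C)c2c(=O)c(O)c(-c3ccc(O[Si](C)(C)C(C)(C)C)c(O[Si](C)(C)C(C)(C)C)c3)oc12 | intermediate
25 | 8-prenylquercetin | CC(C)=CCc1c(O)cc(O)c2c(=O)c(O)c(-c3ccc(O)c(O)c3)oc12 | target

**Step count**

Total: 14 steps. Longest linear sequence: 10 steps (steps 1, 2, 5, 6, 7, 8, 11, 12, 13, 14 from biacetyl; equally 3, 4, 5, 6, 7, 8, 11, 12, 13, 14 from 4-methylpent-3-enoic acid).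

**Steps most likely to fail and fallbacks**

Step 5. The vinylketene may be lost to dimerization or to acylation of the product phenol, and the silyl enol ether or the siloxyalkyne may be degraded by the short-wavelength light before the cycloaddition takes place. The fallback sets out from 9 and comes back at 14. It replaces the photochemical Wolff entry by the thermal cyclobutenone entry to the same vinylketene. Commercial cyclobutane-1,3-dione is O-silylated (TBSCl, Et3N, CH2Cl2, 0 °C) to 3-[(tert-butyldimethylsilyl)oxy]cyclobut-2-en-1-one F1. F1 is then heated with 9 in toluene at 80–110 °C. Four-electron ring opening of F1 should give vinylketene 10 without light and without a diazo compound, and the cascade runs on through 11, 12 and 13 to 14.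

Step 7. Addition to the phenoxide-deactivated, doubly ortho-substituted aldehyde may stall. The lithium alkoxide may also take over the ortho TBS group by a 1,5 oxygen-to-oxygen silyl shift, or the electron-rich benzylic alcohol may ionize to an ortho-quinone methide on work-up. The fallback sets out from 15 and comes back at 24. It gives up the ω-alkoxy ketone and brings in the C3 oxygen at the flavone stage.
- MeMgBr (3 equiv, THF, −78 °C) gives 3-[(tert-butyldimethylsilyl)oxy]-2-(1-hydroxyethyl)-6-(3-methylbut-2-en-1-yl)-5-[(triisopropylsilyl)oxy]phenol F2; its magnesium alkoxide is much less prone to silyl transfer.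
- MnO2 oxidation gives 1-{6-[(tert-butyldimethylsilyl)oxy]-2-hydroxy-3-(3-methylbut-2-en-1-yl)-4-[(triisopropylsilyl)oxy]phenyl}ethan-1-one F3.
- Acylation with 20 (Et3N, DMAP) gives 2-acetyl-3-[(tert-butyldimethylsilyl)oxy]-6-(3-methylbut-2-en-1-yl)-5-[(triisopropylsilyl)oxy]phenyl 3,4-bis[(tert-butyldimethylsilyl)oxy]benzoate F4.
- Baker–Venkataraman rearrangement (LiN(SiMe3)2, THF) gives 1-{3,4-bis[(tert-butyldimethylsilyl)oxy]phenyl}-3-{6-[(tert-butyldimethylsilyl)oxy]-2-hydroxy-3-(3-methylbut-2-en-1-yl)-4-[(triisopropylsilyl)oxy]phenyl}propane-1,3-dione F5.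
- Buffered cyclodehydration (AcOH, NaOAc, 80 °C) gives 2-{3,4-bis[(tert-butyldimethylsilyl)oxy]phenyl}-5-[(tert-butyldimethylsilyl)oxy]-8-(3-methylbut-2-en-1-yl)-7-[(triisopropylsilyl)oxy]-4H-chromen-4-one F6.
- C3 lithiation of F6 (LiN(i-Pr)2, THF, −78 °C), borylation with B(OMe)3 and oxidation of the borate with buffered H2O2 (NaHCO3, 0 °C; alkaline peroxide does not epoxidize the prenyl group) should give 24.

This fallback also removes the MOM group and the acid step from the route.

Step 13. Acid strong enough to dehydrate and to cleave the acetal may also protonate the prenyl alkene, leading to methanol addition or chroman closure onto the transient C8a hydroxyl, or may strip the silyl ethers unevenly. The fallback sets out from 22 and comes back at 24; it separates the two events and uses no Brønsted acid for the deprotection. The diketone is cyclodehydrated under buffered conditions (AcOH, NaOAc, 80 °C) and 23 is isolated. The MOM ether is then removed by thiol-assisted Lewis acid transacetalization (ZnBr2, n-PrSH, CH2Cl2, 0 °C, a few minutes), which is known to spare alkenes and silyl ethers. This fallback makes no compound outside the compound list (F0).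

**Further compounds**

F1 | step 5 | 3-[(tert-butyldimethylsilyl)oxy]cyclobut-2-en-1-one | O=C1CC(O[Si](C)(C)C(C)(C)C)=C1
F2 | step 7 | 3-[(tert-butyldimethylsilyl)oxy]-2-(1-hydroxyethyl)-6-(3-methylbut-2-en-1-yl)-5-[(triisopropylsilyl)oxy]phenol (racemic) | CC(O)c1c(O)c(CC=C(C)C)c(O[Si](C(C)C)(C(C)C)C(C)C)cc1O[Si](C)(C)C(C)(C)C
F3 | step 7 | 1-{6-[(tert-butyldimethylsilyl)oxy]-2-hydroxy-3-(3-methylbut-2-en-1-yl)-4-[(triisopropylsilyl)oxy]phenyl}ethan-1-one | CC(=O)c1c(O)c(CC=C(C)C)c(O[Si](C(C)C)(C(C)C)C(C)C)cc1O[Si](C)(C)C(C)(C)C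
F4 | step 7 | 2-acetyl-3-[(tert-butyldimethylsilyl)oxy]-6-(3-methylbut-2-en-1-yl)-5-[(triisopropylsilyl)oxy]phenyl 3,4-bis[(tert-butyldimethylsilyl)oxy]benzoate | CC(=O)c1c(OC(=O)c2ccc(O[Si](C)(C)C(C)(C)C)c(O[Si](C)(C)C(C)(C)C)c2)c(CC=C(C)C)c(O[Si](C(C)C)(C(C)C)C(C)C)cc1O[Si](C)(C)C(C)(C)C
F5 | step 7 | 1-{3,4-bis[(tert-butyldimethylsilyl)oxy]phenyl}-3-{6-[(tert-butyldimethylsilyl)oxy]-2-hydroxy-3-(3-methylbut-2-en-1-yl)-4-[(triisopropylsilyl)oxy]phenyl}propane-1,3-dione | O=C(CC(=O)c1c(O)c(CC=C(C)C)c(O[Si](C(C)C)(C(C)C)C(C)C)cc1O[Si](C)(C)C(C)(C)C)c1ccc(O[Si](C)(C)C(C)(C)C)c(O[Si](C)(C)C(C)(C)C)c1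
F6 | step 7 | 2-{3,4-bis[(tert-butyldimethylsilyl)oxy]phenyl}-5-[(tert-butyldimethylsilyl)oxy]-8-(3-methylbut-2-en-1-yl)-7-[(triisopropylsilyl)oxy]-4H-chromen-4-one | CC(C)=CCc1c(O[Si](C(C)C)(C(C)C)C(C)C)cc(O[Si](C)(C)C(C)(C)C)c2c(=O)cc(-c3ccc(O[Si](C)(C)C(C)(C)C)c(O[Si](C)(C)C(C)(C)C)c3)oc12
F0 | step 13 | none | none
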